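**Retrosynthetic overview** (drimane locants: ring A = C1–C5 and C10; ring B = C5–C10; C11 = benzylic methine; aryl carbons primed)

1. Target 17 ⇐ diene 11 by functional-group work only: diimide reduction of C6=C7, desilylation, ortho-formylation at C3', O-sulfation at O2', debenzylation.
2. Key disconnection 11 ⇒ 10 (bonds C8–C9 and C5–C10): ring B is an alkylidenecyclohexane whose sp2 ring atom C9 carries the exocyclic C9=C11 bond between quaternary C10 and C8. With a C6=C7 bond added, this is the retron of an allene–diene (4+2) cycloaddition: C10=C9=C11 becomes an aryl allene, C5=C6–C7=C8 an (E,E)-diene, and C1–C4 of ring A the tether.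
3. 10 ⇒ propargylic phosphate 5 + alkylborane 9 (copper-catalysed SN2' coupling); 5 from 2,4,5-trihydroxybenzaldehyde 1 and 1-propynylmagnesium bromide; 9 from 2,2-dimethylpent-4-enal 6 by Takai iodo-olefination, Suzuki coupling and hydroboration.
4. Ring order: the arene is bought; rings A and B form together in step 8 from the acyclic, racemic precursor 10 (ring A through the C5–C10 bond, ring B when the C8–C9 bond forms).

Key step: step 8

Remark (assumption): the aryl sulfates 16 and 17 are written as the neutral hydrogen sulfates as the target is drawn, although they would be handled as sodium or pyridinium salts and acidified only at the end; catalyst-bound gold species of step 8 are transient and are described only in its Why line.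

**Route**

Step 1
Reactants: 1 2,4,5-trihydroxybenzaldehyde
Product: 2 4,5-bis(benzyloxy)-2-hydroxybenzaldehyde
Conditions: BnBr (2.1 equiv), K2CO3 (2.1 equiv), DMF, 0 °C → rt, N2
Reagents that add atoms: benzyl bromide, BrCc1ccccc1
Why: Williamson etherification; the 2-OH is held in a hydrogen bond to the formyl group and is the least nucleophilic, so two equivalents of benzyl bromide should alkylate only the 4- and 5-OH.

Step 2
Reactants: 2 4,5-bis(benzyloxy)-2-hydroxybenzaldehyde
Product: 3 4,5-bis(benzyloxy)-2-(triisopropylsilyloxy)benzaldehyde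
Conditions: TIPSOTf, 2,6-lutidine, CH2Cl2, 0 °C → rt
Reagents that add atoms: triisopropylsilyl trifluoromethanesulfonate, CC(C)[Si](OS(=O)(=O)C(F)(F)F)(C(C)C)C(C)C
Why: Silyl triflate silylation of the chelated phenol; the bulky, poorly nucleophilic OTIPS group is chosen so that it neither migrates to the benzylic alkoxide in step 3 nor attacks the gold-activated allene in step 8.

Step 3
Reactants: 3 4,5-bis(benzyloxy)-2-(triisopropylsilyloxy)benzaldehyde
Product: 4 rac-1-[4,5-bis(benzyloxy)-2-(triisopropylsilyloxy)phenyl]but-2-yn-1-ol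
Conditions: MeC≡CMgBr, THF, −78 → 0 °C; aq. NH4Cl
Reagents that add atoms: 1-propynylmagnesium bromide, CC#C[Mg]Br
Why: Grignard 1,2-addition of the alkynylmagnesium reagent to the aryl aldehyde; the carbinol centre is formed racemic on purpose, because its stereochemical information is erased in step 8.

Step 4
Reactants: 4 rac-1-[4,5-bis(benzyloxy)-2-(triisopropylsilyloxy)phenyl]but-2-yn-1-ol
Product: 5 rac-1-[4,5-bis(benzyloxy)-2-(triisopropylsilyloxy)phenyl]but-2-yn-1-yl diethyl phosphate
Conditions: ClP(O)(OEt)2, N-methylimidazole, CH2Cl2, 0 °C → rt; used crude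
Reagents that add atoms: diethyl chlorophosphate, CCOP(=O)(Cl)OCC
Why: O-phosphorylation under basic conditions installs the leaving group for γ-selective copper-catalysed substitution without ionising the electron-rich benzylic centre.

Step 5
Reactants: 6 2,2-dimethylpent-4-enal
Product: 7 (E)-1-iodo-3,3-dimethylhexa-1,5-diene
Conditions: CrCl2 (6 equiv), CHI3 (2 equiv), THF, 0 °C → rt, dark
Reagents that add atoms: iodoform, IC(I)I
Why: Takai iodo-olefination (gem-dichromium reagent from iodoform and divalent chromium) should convert the α-quaternary aldehyde into the (E)-vinyl iodide and leave the isolated terminal alkene untouched.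

Step 6
Reactants: 7 (E)-1-iodo-3,3-dimethylhexa-1,5-diene
Product: 8 (5E,7E)-4,4-dimethylnona-1,5,7-triene
Conditions: (E)-MeCH=CHB(OH)2, Pd(PPh3)4 (5 mol%), aq. K3PO4, THF, 50 °C
Reagents that add atoms: (E)-prop-1-en-1-ylboronic acid, C/C=C/B(O)O
Why: Suzuki–Miyaura coupling on zerovalent palladium proceeds with retention at both alkenyl partners and so fixes the (E,E)-diene.

Step 7
Reactants: 8 (5E,7E)-4,4-dimethylnona-1,5,7-triene; 5 rac-1-[4,5-bis(benzyloxy)-2-(triisopropylsilyloxy)phenyl]but-2-yn-1-yl diethyl phosphate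
Product: 10 rac-(8E,10E)-1-[4,5-bis(benzyloxy)-2-(triisopropylsilyloxy)phenyl]-3,7,7-trimethyldodeca-1,2,8,10-tetraene (racemic allene axis), via alkylborane 9 (not isolated)
Conditions: 9-BBN dimer, THF, rt → 60 °C; then 5, CuOAc (10 mol%), t-BuOK (1 equiv), THF, rt
Reagents that add atoms: 9-borabicyclo[3.3.1]nonane, B1C2CCCC1CCC2 (its atoms stay in 9 only)
Why: 9-BBN hydroborates the terminal alkene in preference to the hindered conjugated diene, and the resulting alkylborate transfers its alkyl group to monovalent copper for γ-selective SN2' substitution of the propargylic phosphate, a known copper-catalysed allene synthesis; the allene axis is formed racemic.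

Step 8
Reactants: 10 rac-(8E,10E)-1-[4,5-bis(benzyloxy)-2-(triisopropylsilyloxy)phenyl]-3,7,7-trimethyldodeca-1,2,8,10-tetraene
Product: 11 (2S,4aS,8aS)-1-{(E)-[4,5-bis(benzyloxy)-2-(triisopropylsilyloxy)phenyl]methylidene}-2,5,5,8a-tetramethyl-1,2,4a,5,6,7,8,8a-octahydronaphthalene (trans-fused; C6=C7 double bond in drimane locants)
Conditions: L*AuCl (5 mol%; L* = 1,1'-binaphthyl-2,2'-diyl N,N-bis(1-phenylethyl)phosphoramidite, ligand enantiomer chosen to give the (2S,4aS,8aS) product), AgSbF6 (5 mol%), CH2Cl2, −30 → 0 °C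
Reagents that add atoms: none
Why: Proposed new method: the cationic chiral phosphoramidite complex of monovalent gold should convert the allene of 10 into a planar gold-bound allyl cation (charge shared by tertiary C10 and benzylic C11, aryl anti to C10), which adds to the termini C5 and C8 of the (E,E)-diene in a concerted (4+3) cycloaddition (bonds C10–C5 and C11–C8) to give a cycloheptenyl gold carbene at C9; a 1,2-alkyl shift of C8 from C11 to C9 with loss of the gold fragment then makes the C8–C9 bond and the exocyclic C9=C11 bond, so that the net result is the (4+2) adduct across C9=C10. The closest known reaction type is the enantioselective intramolecular (4+2) cycloaddition of allene-dienes catalysed by phosphite or phosphoramidite complexes of monovalent gold, established for three-atom tethers, dialkyl-substituted allene termini and tertiary ring-fusion carbons; the four-carbon tether, the quaternary ring-fusion carbon and the aryl-stabilised allene terminus are the untested elements. Ring A closes through the tether when the diene terminus C5 attacks C10 (exo with respect to both π systems, chair-like tether), and ring B closes by contraction of the first-formed seven-membered ring at the moment the C8–C9 bond forms. C5 and C8 are set relative to each other by suprafacial addition to the (E,E)-diene and retention at the migrating C8 (H-5 and H-8 cis, hence 8-methyl cis to 10-methyl); C10 is set relative to C5 by the chair-like extended transition state in which the gold-bearing C9 arm and the diene arm are pseudo-equatorial and the C10 methyl axial (trans ring fusion); the absolute sense comes from the chiral ligand, because both enantiomers of the racemic allene converge on the same planar allyl cation. The step needs (4+2) over (4+3) selectivity, E geometry and chemoselectivity for the diene: C10 has no hydrogen and the π-acidic ligand favours the alkyl over the hydride shift, the aryl group stays anti to quaternary C10 in the allyl cation and by least motion ends cis to C8 (E), and the bulky, poorly nucleophilic ortho-OTIPS group is there to prevent oxygen attack on C10 (chromene formation).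

Step 9
Reactants: 11 (2S,4aS,8aS)-1-{(E)-[4,5-bis(benzyloxy)-2-(triisopropylsilyloxy)phenyl]methylidene}-2,5,5,8a-tetramethyl-1,2,4a,5,6,7,8,8a-octahydronaphthalene
Product: 12 (2S,4aS,8aS)-1-{(E)-[4,5-bis(benzyloxy)-2-(triisopropylsilyloxy)phenyl]methylidene}-2,5,5,8a-tetramethyldecahydronaphthalene
Conditions: 2-nitrobenzenesulfonohydrazide (excess, in portions), Et3N, CH2Cl2, rt
Reagents that add atoms: none
Why: Diimide reduction (concerted syn transfer of H2) is very sensitive to substitution and should saturate the cis-disubstituted ring alkene C6=C7 while leaving the hindered trisubstituted styrene, the benzyl ethers and the silyl ether; no stereocenter is formed or touched.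

Step 10
Reactants: 12 (2S,4aS,8aS)-1-{(E)-[4,5-bis(benzyloxy)-2-(triisopropylsilyloxy)phenyl]methylidene}-2,5,5,8a-tetramethyldecahydronaphthalene
Product: 13 4,5-bis(benzyloxy)-2-{(E)-[(2S,4aS,8aS)-2,5,5,8a-tetramethyloctahydronaphthalen-1(2H)-ylidene]methyl}phenol
Conditions: Bu4NF, AcOH (1:1), THF, 0 °C
Reagents that add atoms: none
Why: Fluoride cleavage of the aryl silyl ether, buffered with acetic acid so that the ortho-hydroxystyrene sees neither strong acid (spirocyclisation onto C9) nor strong base; benzyl ethers are inert.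

Step 11
Reactants: 13 4,5-bis(benzyloxy)-2-{(E)-[(2S,4aS,8aS)-2,5,5,8a-tetramethyloctahydronaphthalen-1(2H)-ylidene]methyl}phenol
Product: 15 5,6-bis(benzyloxy)-2-hydroxy-3-{(E)-[(2S,4aS,8aS)-2,5,5,8a-tetramethyloctahydronaphthalen-1(2H)-ylidene]methyl}benzaldehyde, via hydroxymethylphenol 14 (not isolated)
Conditions: MgCl2, Et3N, (CH2O)n, THF, reflux
Reagents that add atoms: paraformaldehyde (as formaldehyde), C=O
Why: Magnesium-mediated ortho-formylation of phenols (Casnati–Skattebøl): the magnesium phenoxide delivers formaldehyde to C3', the only free ortho position, and the hydroxymethyl intermediate is oxidised by a second formaldehyde in an Oppenauer-type hydride transfer.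

Step 12
Reactants: 15 5,6-bis(benzyloxy)-2-hydroxy-3-{(E)-[(2S,4aS,8aS)-2,5,5,8a-tetramethyloctahydronaphthalen-1(2H)-ylidene]methyl}benzaldehyde
Product: 16 3,4-bis(benzyloxy)-2-formyl-6-{(E)-[(2S,4aS,8aS)-2,5,5,8a-tetramethyloctahydronaphthalen-1(2H)-ylidene]methyl}phenyl hydrogen sulfate
Conditions: SO3·pyridine (5 equiv), pyridine, 50 °C; NaHCO3 work-up
Reagents that add atoms: sulfur trioxide–pyridine complex, [O-]S(=O)(=O)[n+]1ccccc1
Why: O-sulfation of a phenol with a sulfur trioxide–amine complex; the 2'-OH is the only free hydroxyl, so regioselectivity is secured by the two benzyl ethers.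

Step 13
Reactants: 16 3,4-bis(benzyloxy)-2-formyl-6-{(E)-[(2S,4aS,8aS)-2,5,5,8a-tetramethyloctahydronaphthalen-1(2H)-ylidene]methyl}phenyl hydrogen sulfate
Product: 17 2-formyl-3,4-dihydroxy-6-{(E)-[(2S,4aS,8aS)-2,5,5,8a-tetramethyloctahydronaphthalen-1(2H)-ylidene]methyl}phenyl hydrogen sulfate (CNP0149861.1)
Conditions: H2 (1 atm), 10% Pd/C, EtOAc–MeOH, rt, stopped at full debenzylation; H+-form resin, 0 °C
Reagents that add atoms: none
Why: Hydrogenolysis of aryl benzyl ethers on palladium is fast, whereas the aryl sulfate is inert and the chelated aldehyde and the styrene shielded by quaternary C10 and the axial 8-methyl should react much more slowly; no stereocenter is affected.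

**Compound list**

1 | 2,4,5-trihydroxybenzaldehyde | O=Cc1cc(O)c(O)cc1O | starting material
2 | 4,5-bis(benzyloxy)-2-hydroxybenzaldehyde | O=Cc1cc(OCc2ccccc2)c(OCc2ccccc2)cc1O | intermediate
3 | 4,5-bis(benzyloxy)-2-(triisopropylsilyloxy)benzaldehyde | O=Cc1cc(OCc2ccccc2)c(OCc2ccccc2)cc1O[Si](C(C)C)(C(C)C)C(C)C | intermediate
4 | rac-1-[4,5-bis(benzyloxy)-2-(triisopropylsilyloxy)phenyl]but-2-yn-1-ol | CC#CC(O)c1cc(OCc2ccccc2)c(OCc2ccccc2)cc1O[Si](C(C)C)(C(C)C)C(C)C | intermediate
5 | rac-1-[4,5-bis(benzyloxy)-2-(triisopropylsilyloxy)phenyl]but-2-yn-1-yl diethyl phosphate | CC#CC(OP(=O)(OCC)OCC)c1cc(OCc2ccccc2)c(OCc2ccccc2)cc1O[Si](C(C)C)(C(C)C)C(C)C | intermediate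
6 | 2,2-dimethylpent-4-enal | C=CCC(C)(C)C=O | starting material
7 | (E)-1-iodo-3,3-dimethylhexa-1,5-diene | C=CCC(C)(C)/C=C/I | intermediate
8 | (5E,7E)-4,4-dimethylnona-1,5,7-triene | C=CCC(C)(C)/C=C/C=C/C | intermediate
9 | 9-[(5E,7E)-4,4-dimethylnona-5,7-dien-1-yl]-9-borabicyclo[3.3.1]nonane | C/C=C/C=C/C(C)(C)CCCB1C2CCCC1CCC2 | intermediate (not isolated)
10 | rac-(8E,10E)-1-[4,5-bis(benzyloxy)-2-(triisopropylsilyloxy)phenyl]-3,7,7-trimethyldodeca-1,2,8,10-tetraene | C/C=C/C=C/C(C)(C)CCCC(C)=C=Cc1cc(OCc2ccccc2)c(OCc2ccccc2)cc1O[Si](C(C)C)(C(C)C)C(C)C | intermediate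
11 | (2S,4aS,8aS)-1-{(E)-[4,5-bis(benzyloxy)-2-(triisopropylsilyloxy)phenyl]methylidene}-2,5,5,8a-tetramethyl-1,2,4a,5,6,7,8,8a-octahydronaphthalene | C[C@H]1C=C[C@H]2C(C)(C)CCC[C@]2(C)/C1=C/c1cc(OCc3ccccc3)c(OCc3ccccc3)cc1O[Si](C(C)C)(C(C)C)C(C)C | intermediate
12 | (2S,4aS,8aS)-1-{(E)-[4,5-bis(benzyloxy)-2-(triisopropylsilyloxy)phenyl]methylidene}-2,5,5,8a-tetramethyldecahydronaphthalene | C[C@H]1CC[C@H]2C(C)(C)CCC[C@]2(C)/C1=C/c1cc(OCc3ccccc3)c(OCc3ccccc3)cc1O[Si](C(C)C)(C(C)C)C(C)C | intermediate
13 | 4,5-bis(benzyloxy)-2-{(E)-[(2S,4aS,8aS)-2,5,5,8a-tetramethyloctahydronaphthalen-1(2H)-ylidene]methyl}phenol | C[C@H]1CC[C@H]2C(C)(C)CCC[C@]2(C)/C1=C/c1cc(OCc3ccccc3)c(OCc3ccccc3)cc1O | intermediate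
14 | 3,4-bis(benzyloxy)-2-(hydroxymethyl)-6-{(E)-[(2S,4aS,8aS)-2,5,5,8a-tetramethyloctahydronaphthalen-1(2H)-ylidene]methyl}phenol | C[C@H]1CC[C@H]2C(C)(C)CCC[C@]2(C)/C1=C/c1cc(OCc3ccccc3)c(OCc3ccccc3)c(CO)c1O | intermediate (not isolated)
15 | 5,6-bis(benzyloxy)-2-hydroxy-3-{(E)-[(2S,4aS,8aS)-2,5,5,8a-tetramethyloctahydronaphthalen-1(2H)-ylidene]methyl}benzaldehyde | C[C@H]1CC[C@H]2C(C)(C)CCC[C@]2(C)/C1=C/c1cc(OCc3ccccc3)c(OCc3ccccc3)c(C=O)c1O | intermediate
16 | 3,4-bis(benzyloxy)-2-formyl-6-{(E)-[(2S,4aS,8aS)-2,5,5,8a-tetramethyloctahydronaphthalen-1(2H)-ylidene]methyl}phenyl hydrogen sulfate | C[C@H]1CC[C@H]2C(C)(C)CCC[C@]2(C)/C1=C/c1cc(OCc3ccccc3)c(OCc3ccccc3)c(C=O)c1OS(=O)(=O)O | intermediate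
17 | 2-formyl-3,4-dihydroxy-6-{(E)-[(2S,4aS,8aS)-2,5,5,8a-tetramethyloctahydronaphthalen-1(2H)-ylidene]methyl}phenyl hydrogen sulfate | C[C@H]1CC[C@H]2C(C)(C)CCC[C@]2(C)/C1=C/c1cc(O)c(O)c(C=O)c1OS(=O)(=O)O | target

**Step count**

Total: 13 steps. Longest linear sequence: 11 steps (1–4, then 7–13).

**Steps most likely to fail**

1. Step 8 (Proposed new method). The gold carbene may undergo a 1,2-hydride shift instead of ring contraction and give the seven-membered (4+3) skeleton. The tether may also close with cis ring fusion, enantioinduction at the quaternary centre may be poor, or the allyl cation may lose a proton to an aryl diene. The fallback sets out from alcohol 4 and alkylborane 9 and returns at 11. MnO2 oxidation of 4 should give ynone F1. Copper-catalysed syn-hydroalkylation of F1 with 9 (CuOAc, P(OPh)3, t-BuOK, t-BuOH), as established for alkynoates, should give (E)-dienone F2 with the chain trans to the aroyl group. A Lewis-acid-promoted intramolecular Diels–Alder reaction of F2 (triflimide salt of (S)-1-(2-methylphenyl)-3,3-diphenyltetrahydro-1H,3H-pyrrolo[1,2-c][1,3,2]oxazaborole, CH2Cl2, −40 °C) should pass through the endo transition state, which for this (E)-dienophile is the trans-fused one, to ketone F3 with the C8–C9 and C5–C10 bonds in place. LiAlH4 reduction to benzylic alcohol F4 and dehydration (MsCl, Et3N, then DBU) through the benzylic cation should then give the thermodynamically favoured (E)-alkene 11.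

2. Step 11. Electrophilic attack at C3', crowded between the phenoxide and the 4'-benzyloxy group, may be slow, leading to recovered phenol or phenol–formaldehyde oligomerisation. The fallback sets out from phenol 13 and returns at 15. MOMCl and i-Pr2NEt give methoxymethyl ether F5. Directed ortho-lithiation at C3', the position between two oxygen substituents (s-BuLi, TMEDA, THF, −78 °C), and a DMF quench give aldehyde F6. Neutral removal of the acetal (ZnBr2, n-PrSH, CH2Cl2, 0 °C) then gives 15.

3. Step 12. Sulfation of the hydrogen-bonded, doubly ortho-substituted phenol may be incomplete, and the sulfate may be lost by hydrolysis during work-up. The fallback sets out from 15 and returns at 16. Sulfuryl transfer with 2,2,2-trichloroethyl chlorosulfate (Et3N, DMAP, THF) gives the robust, chromatographable trichloroethyl sulfate F7. Reductive unmasking (Zn, HCO2NH4, MeOH, rt) then releases 16.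

**Further compounds**

F1 | step 8 | 1-[4,5-bis(benzyloxy)-2-(triisopropylsilyloxy)phenyl]but-2-yn-1-one | CC#CC(=O)c1cc(OCc2ccccc2)c(OCc2ccccc2)cc1O[Si](C(C)C)(C(C)C)C(C)C
F2 | step 8 | (2E,8E,10E)-1-[4,5-bis(benzyloxy)-2-(triisopropylsilyloxy)phenyl]-3,7,7-trimethyldodeca-2,8,10-trien-1-one | C/C=C/C=C/C(C)(C)CCC/C(C)=C/C(=O)c1cc(OCc2ccccc2)c(OCc2ccccc2)cc1O[Si](C(C)C)(C(C)C)C(C)C
F3 | step 8 | [4,5-bis(benzyloxy)-2-(triisopropylsilyloxy)phenyl][(1S,2S,4aS,8aS)-2,5,5,8a-tetramethyl-1,2,4a,5,6,7,8,8a-octahydronaphthalen-1-yl]methanone | C[C@H]1C=C[C@H]2C(C)(C)CCC[C@]2(C)[C@H]1C(=O)c1cc(OCc3ccccc3)c(OCc3ccccc3)cc1O[Si](C(C)C)(C(C)C)C(C)C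
F4 | step 8 | [4,5-bis(benzyloxy)-2-(triisopropylsilyloxy)phenyl][(1S,2S,4aS,8aS)-2,5,5,8a-tetramethyl-1,2,4a,5,6,7,8,8a-octahydronaphthalen-1-yl]methanol (carbinol epimers) | C[C@H]1C=C[C@H]2C(C)(C)CCC[C@]2(C)[C@H]1C(O)c1cc(OCc3ccccc3)c(OCc3ccccc3)cc1O[Si](C(C)C)(C(C)C)C(C)C
F5 | step 11 | (2S,4aS,8aS)-1-{(E)-[4,5-bis(benzyloxy)-2-(methoxymethoxy)phenyl]methylidene}-2,5,5,8a-tetramethyldecahydronaphthalene | C[C@H]1CC[C@H]2C(C)(C)CCC[C@]2(C)/C1=C/c1cc(OCc3ccccc3)c(OCc3ccccc3)cc1OCOC
F6 | step 11 | 5,6-bis(benzyloxy)-2-(methoxymethoxy)-3-{(E)-[(2S,4aS,8aS)-2,5,5,8a-tetramethyloctahydronaphthalen-1(2H)-ylidene]methyl}benzaldehyde | C[C@H]1CC[C@H]2C(C)(C)CCC[C@]2(C)/C1=C/c1cc(OCc3ccccc3)c(OCc3ccccc3)c(C=O)c1OCOC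
F7 | step 12 | 3,4-bis(benzyloxy)-2-formyl-6-{(E)-[(2S,4aS,8aS)-2,5,5,8a-tetramethyloctahydronaphthalen-1(2H)-ylidene]methyl}phenyl 2,2,2-trichloroethyl sulfate | C[C@H]1CC[C@H]2C(C)(C)CCC[C@]2(C)/C1=C/c1cc(OCc3ccccc3)c(OCc3ccccc3)c(C=O)c1OS(=O)(=O)OCC(Cl)(Cl)Cl
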